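**Plan**

Numbering follows germacrane: carbocycle C1–C10, lactone O–C12(=O)–C11=C7–C6, C13 = CH2OH on C11, C14 and C15 = methyls on C10 and C4.
Enabling feature: both olefinic carbons of the butenolide carry an oxygenated carbon (C11–C13H2O, C7–C8HO). The ring is therefore a but-2-yne-1,4-diol unit (C8–C7≡C11–C13) plus an aldehyde (C6) plus CO (C12). Its C6–C7 edge is shared with the ten-membered ring, so one [2+2+1] event can close both rings.
Retrosynthesis: cut the C8–O tiglate; cut C6–C7, C11–C12 and C12–O together (acyclic epoxy-ynal 16 + CO); remove the C4–C5 epoxide oxygen; cut C1–C10 (fragments A = 3 and B = 11); cut C7–C8 (enal 7 + alkyne 8).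
Forward: the chain is joined at C7–C8, then at C1–C10; the epoxide follows; carbocycle and butenolide arise together in step 11; the tiglate comes last.
Stereochemistry: C8 comes from zinc–ProPhenol alkynylation, C1 from a ligand-controlled Nozaki–Hiyama–Kishi coupling, C4/C5 from Sharpless epoxidation, and C6 is relayed from the C4/C5 oxirane in the key step. The 9Z alkene comes from trans-hydroalumination–iodination of but-2-yn-1-ol; the 4E geometry and the E-tiglate are bought.

Key step: step 11

Assumption: the (R,R)-ProPhenol ligand (step 4) and the (S)-oxazoline–sulfonamide ligand (step 6) are taken to give the configurations drawn; both ligands exist in either enantiomeric form, so the antipode is used if a model reaction shows the opposite sense.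

**Step 1**
Reactants: 1 geranyl acetate
Product: 3 (2E)-3-methyl-6-oxohex-2-en-1-yl acetate (fragment A), via secondary ozonide 2 (not isolated)
Conditions: O3 (1.0 equiv), CH2Cl2, −78 °C; then PPh3, −78 °C to rt
Reagents that add atoms: ozone, [O-][O+]=O
Why: Ozonolysis (Criegee mechanism) with one equivalent of ozone should select the electron-rich isopropylidene alkene over the alkene deactivated by the allylic acetate, and reductive work-up gives the C1 aldehyde.

**Step 2**
Reactants: 4 but-2-yn-1-ol
Product: 6 (2Z)-3-iodobut-2-en-1-ol, via cyclic alkenylalanate 5 (not isolated)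
Conditions: NaAlH2(OCH2CH2OMe)2, Et2O, 0 °C to rt; then I2, THF, −78 °C to 0 °C
Reagents that add atoms: iodine, II
Why: Hydroxyl-directed trans-hydroalumination of a propargylic alcohol gives the five-membered alanate 5, and iodinolysis with retention places iodine cis to CH2OH, which fixes the future 9Z geometry.

**Step 3**
Reactants: 6 (2Z)-3-iodobut-2-en-1-ol
Product: 7 (2Z)-3-iodobut-2-enal
Conditions: MnO2, CH2Cl2, rt, dark
Reagents that add atoms: none
Why: Heterogeneous MnO2 oxidation of an allylic alcohol is neutral, stops at the aldehyde and should leave the Z-iodoalkene unisomerised if the enal is used at once.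

**Step 4**
Reactants: 7 (2Z)-3-iodobut-2-enal; 8 tert-butyldimethyl(prop-2-yn-1-yloxy)silane
Product: 10 (4S,5Z)-1-[(tert-butyldimethylsilyl)oxy]-6-iodohept-5-en-2-yn-4-ol, via alkynyl(methyl)zinc 9 (not isolated)
Conditions: 8, ZnMe2, (R,R)-ProPhenol [2,6-bis{[(R)-2-(hydroxydiphenylmethyl)pyrrolidin-1-yl]methyl}-4-methylphenol] (20 mol %), Ph3P=O (40 mol %), toluene, rt; then 7, 0 °C
Reagents that add atoms: none
Why: In the dinuclear zinc–ProPhenol asymmetric alkynylation of an α,β-unsaturated aldehyde, the alkynylzinc 9 is delivered inside the chiral pocket to the Re face of 7 and sets C8 as S.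

**Step 5**
Reactants: 10 (4S,5Z)-1-[(tert-butyldimethylsilyl)oxy]-6-iodohept-5-en-2-yn-4-ol
Product: 11 triethylsilyl ether of 10 (fragment B)
Conditions: Et3SiCl, imidazole, CH2Cl2, 0 °C
Reagents that add atoms: chlorotriethylsilane, CC[Si](Cl)(CC)CC
Why: Standard imidazole-promoted silylation gives a C8 ether that cannot ionise on nickel and can later be cleaved in the presence of the bulkier silyl ethers.

**Step 6**
Reactants: 11 fragment B; 3 fragment A
Product: 12 (2E,6R,7Z,9S)-12-[(tert-butyldimethylsilyl)oxy]-6-hydroxy-3,7-dimethyl-9-[(triethylsilyl)oxy]dodeca-2,7-dien-10-yn-1-yl acetate (germacrane 1R,8S)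
Conditions: CrCl2, NiCl2 (cat.), (S)-N-[2-(4-isopropyl-4,5-dihydrooxazol-2-yl)-6-methylphenyl]methanesulfonamide, Et3N, THF, rt
Reagents that add atoms: none
Why: In the asymmetric Nozaki–Hiyama–Kishi coupling, the trisubstituted alkenyl iodide is transferred with retention of geometry through nickel to chromium, and the chromium-bound sulfonamide ligand directs attack to the Si face of the aldehyde, giving 1R, while ester, alkyne and silyl ethers are tolerated.

**Step 7**
Reactants: 12 C1 alcohol
Product: 13 C1 tert-butyldimethylsilyl ether of 12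
Conditions: t-BuMe2SiOSO2CF3, 2,6-lutidine, CH2Cl2, −78 °C
Reagents that add atoms: tert-butyldimethylsilyl trifluoromethanesulfonate, CC(C)(C)[Si](C)(C)OS(=O)(=O)C(F)(F)F
Why: Silyl triflate silylation protects the hindered secondary allylic alcohol at low temperature, and no acid-labile epoxide is present yet.

**Step 8**
Reactants: 13 acetate
Product: 14 (2E,6R,7Z,9S)-6,12-bis[(tert-butyldimethylsilyl)oxy]-3,7-dimethyl-9-[(triethylsilyl)oxy]dodeca-2,7-dien-10-yn-1-ol
Conditions: K2CO3 (cat.), MeOH, 0 °C
Reagents that add atoms: none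
Why: Base-catalysed transesterification (methanolysis) removes the only ester and leaves the three silyl ethers in place.

**Step 9**
Reactants: 14 allylic alcohol
Product: 15 [(2R,3R)-3-{(3R,4Z,6S)-3,9-bis[(tert-butyldimethylsilyl)oxy]-4-methyl-6-[(triethylsilyl)oxy]non-4-en-7-yn-1-yl}-3-methyloxiran-2-yl]methanol (germacrane 1R,4R,5R,8S)
Conditions: Ti(OiPr)4, D-(−)-diethyl tartrate, t-BuOOH, 4 Å molecular sieves, CH2Cl2, −20 °C
Reagents that add atoms: tert-butyl hydroperoxide, CC(C)(C)OO
Why: In the Sharpless asymmetric epoxidation only the alkene with a free allylic hydroxyl binds titanium, and the D-(−)-tartrate delivers oxygen to the face of this geraniol-type E-alkene that gives the trans (4R,5R)-epoxide under reagent control.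

**Step 10**
Reactants: 15 epoxy alcohol
Product: 16 (2S,3R)-3-{(3R,4Z,6S)-3,9-bis[(tert-butyldimethylsilyl)oxy]-4-methyl-6-[(triethylsilyl)oxy]non-4-en-7-yn-1-yl}-3-methyloxirane-2-carbaldehyde (epoxy-ynal; same spatial arrangement as 15, the C5 descriptor changes by priority only)
Conditions: 2,2,6,6-tetramethylpiperidin-1-oxyl (cat.), PhI(OAc)2, CH2Cl2, rt
Reagents that add atoms: none
Why: The oxoammonium (TEMPO) oxidation of a primary alcohol stops at the aldehyde under almost neutral conditions that spare the epoxide, the alkyne and the silyl ethers.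

**Step 11**
Reactants: 16 epoxy-ynal
Product: 18 (1R,4R,5R,6S,8S,9Z)-1,13-bis[(tert-butyldimethylsilyl)oxy]-4,5-epoxy-8-[(triethylsilyl)oxy]germacra-7(11),9-dien-12,6-olide, via nickeladihydrofuran 17 (not isolated)
Conditions: Ni(cod)2 (1.1 equiv) and 1,3-bis(2,6-diisopropylphenyl)imidazol-2-ylidene (IPr, 1.1 equiv) premixed, toluene; slow addition of 16 (final 2 mM), rt to 45 °C; then CO (1 atm), rt
Reagents that add atoms: carbon monoxide, [C-]#[O+]
Why: Proposed new method: premixed Ni(cod)2/IPr gives a zerovalent nickel fragment that binds the C7≡C11 alkyne and the C6 aldehyde of 16 and couples them by oxidative cyclization to the divalent nickeladihydrofuran 17 (C6–C7 formed), after which CO inserts into the Ni–C11 bond and C12–O reductive elimination releases 18, in sum a stepwise hetero-Pauson–Khand [2+2+1]. The closest known reaction types are the nickel-catalysed reductive macrocyclization of ynals (same oxidative cyclization, ended by a silane), the carbonylation of isolated nickeladihydrofurans to butenolides, and the molybdenum-, ruthenium- or titanium-mediated hetero-Pauson–Khand reaction of ynals, which so far closes only five- and six-membered carbocycles; what is new is their merger in a ten-membered closure. The carbocycle closes 10-exo-dig at the alkyne (C7 attacked, C11 left exocyclic on nickel) with the carbonyl oxygen exocyclic, the butenolide closes by contraction of the six-membered acylnickelacycle, and the syn addition across the alkyne places C6 cis to C12 and C8 cis to C13 as the lactone demands. The one new stereocenter, C6, is controlled by the adjacent oxirane: the C15 methyl, cis to C6, holds the aldehyde in the rotamer with C6–H over C15 and the oxygen turned to the periphery (A1,3-type strain), and C7 approaches anti to the C5–O bond, which gives the threo 5R,6S array. Regioselectivity (C7 rather than C11, which would give an eleven-membered ring with an endocyclic E-alkene) is secured by the bulky carbene, which keeps the small CH2OSi group next to nickel and sends the branched C8 terminus to the bond-forming carbon. Chemoselectivity rests on the substrate design: the epoxide blocks the conjugate pathways open to an enal, silyl ethers instead of esters at C8 and C13 cannot ionise on zerovalent nickel, and slow addition at high dilution to stoichiometric nickel disfavours oligomers.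

**Step 12**
Reactants: 18 tris-silyl macrocycle
Product: 19 (1R,4R,5R,6S,8S,9Z)-1,13-bis[(tert-butyldimethylsilyl)oxy]-4,5-epoxy-8-hydroxygermacra-7(11),9-dien-12,6-olide
Conditions: pyridinium p-toluenesulfonate (cat.), MeOH–CH2Cl2, 0 °C
Reagents that add atoms: none
Why: Acid-catalysed methanolysis distinguishes silyl ethers by the size of the groups on silicon, so the triethylsilyl ether should go well before either tert-butyldimethylsilyl ether, and the mild acid should spare the epoxide.

**Step 13**
Reactants: 19 C8 alcohol; 20 tigloyl chloride [(2E)-2-methylbut-2-enoyl chloride]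
Product: 21 (1R,4R,5R,6S,8S,9Z)-1,13-bis[(tert-butyldimethylsilyl)oxy]-4,5-epoxy-8-(tigloyloxy)germacra-7(11),9-dien-12,6-olide
Conditions: pyridine, 4-(dimethylamino)pyridine (cat.), CH2Cl2, 0 °C to rt
Reagents that add atoms: none
Why: DMAP-catalysed acylation with the acid chloride esterifies the only free hydroxyl with retention at C8, and the weak base avoids deprotonation at C6 and deconjugation of the E-configured acyl group.

**Step 14**
Reactants: 21 bis-silyl tiglate
Product: 22 target, (1R,4R,5R,6S,8S,9Z)-4,5-epoxy-1,13-dihydroxy-8-(tigloyloxy)germacra-7(11),9-dien-12,6-olide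
Conditions: HF·pyridine, pyridine, THF, 0 °C to rt
Reagents that add atoms: none
Why: Fluoride-driven desilylation in a pyridine-buffered, non-basic medium frees C1–OH and C13–OH without epimerising C6, migrating the tiglate or opening the epoxide.

**Compound list**

1 | geranyl acetate, (2E)-3,7-dimethylocta-2,6-dien-1-yl acetate | CC(C)=CCC/C(C)=C/COC(C)=O | starting material
2 | secondary ozonide (1,2,4-trioxolane) of the isopropylidene alkene of 1 | CC1(C)OOC(CC/C(C)=C/COC(C)=O)O1 | intermediate
3 | (2E)-3-methyl-6-oxohex-2-en-1-yl acetate (fragment A) | O=CCC/C(C)=C/COC(C)=O | intermediate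
4 | but-2-yn-1-ol | CC#CCO | starting material
5 | sodium cyclic alkenylalanate from 4 (five-membered O–Al–C ring) | [Na+].CC1=CCO[Al-]1(OCCOC)OCCOC | intermediate
6 | (2Z)-3-iodobut-2-en-1-ol | C/C(I)=C/CO | intermediate
7 | (2Z)-3-iodobut-2-enal | C/C(I)=C/C=O | intermediate
8 | tert-butyldimethyl(prop-2-yn-1-yloxy)silane | C#CCO[Si](C)(C)C(C)(C)C | starting material
9 | methyl{3-[(tert-butyldimethylsilyl)oxy]prop-1-yn-1-yl}zinc | C[Zn]C#CCO[Si](C)(C)C(C)(C)C | intermediate
10 | (4S,5Z)-1-[(tert-butyldimethylsilyl)oxy]-6-iodohept-5-en-2-yn-4-ol | O[C@H](C#CCO[Si](C)(C)C(C)(C)C)/C=C(/C)I | intermediate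
11 | (4S,5Z)-1-[(tert-butyldimethylsilyl)oxy]-6-iodo-4-[(triethylsilyl)oxy]hept-5-en-2-yne (fragment B) | CC[Si](CC)(CC)O[C@H](C#CCO[Si](C)(C)C(C)(C)C)/C=C(/C)I | intermediate
12 | (2E,6R,7Z,9S)-12-[(tert-butyldimethylsilyl)oxy]-6-hydroxy-3,7-dimethyl-9-[(triethylsilyl)oxy]dodeca-2,7-dien-10-yn-1-yl acetate | CC[Si](CC)(CC)O[C@H](C#CCO[Si](C)(C)C(C)(C)C)/C=C(/C)[C@H](O)CC/C(C)=C/COC(C)=O | intermediate
13 | (2E,6R,7Z,9S)-6,12-bis[(tert-butyldimethylsilyl)oxy]-3,7-dimethyl-9-[(triethylsilyl)oxy]dodeca-2,7-dien-10-yn-1-yl acetate | CC[Si](CC)(CC)O[C@H](C#CCO[Si](C)(C)C(C)(C)C)/C=C(/C)[C@H](O[Si](C)(C)C(C)(C)C)CC/C(C)=C/COC(C)=O | intermediate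
14 | (2E,6R,7Z,9S)-6,12-bis[(tert-butyldimethylsilyl)oxy]-3,7-dimethyl-9-[(triethylsilyl)oxy]dodeca-2,7-dien-10-yn-1-ol | CC[Si](CC)(CC)O[C@H](C#CCO[Si](C)(C)C(C)(C)C)/C=C(/C)[C@H](O[Si](C)(C)C(C)(C)C)CC/C(C)=C/CO | intermediate
15 | (2R,3R)-epoxy alcohol from 14 (germacrane 1R,4R,5R,8S) | CC[Si](CC)(CC)O[C@H](C#CCO[Si](C)(C)C(C)(C)C)/C=C(/C)[C@H](O[Si](C)(C)C(C)(C)C)CC[C@@]1(C)O[C@@H]1CO | intermediate
16 | (2S,3R)-epoxy aldehyde (epoxy-ynal) from 15 | CC[Si](CC)(CC)O[C@H](C#CCO[Si](C)(C)C(C)(C)C)/C=C(/C)[C@H](O[Si](C)(C)C(C)(C)C)CC[C@@]1(C)O[C@@H]1C=O | intermediate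
17 | (IPr)nickeladihydrofuran, ring O–Ni–C11=C7–C6 fused to the ten-membered ring | CC[Si](CC)(CC)O[C@H]1/C=C(/C)[C@H](O[Si](C)(C)C(C)(C)C)CC[C@@]2(C)O[C@@H]2[C@H]2O[Ni-](C3=[N+](c4c(C(C)C)cccc4C(C)C)C=CN3c3c(C(C)C)cccc3C(C)C)C(CO[Si](C)(C)C(C)(C)C)=C12 | intermediate
18 | (1R,4R,5R,6S,8S,9Z)-1,13-bis[(tert-butyldimethylsilyl)oxy]-4,5-epoxy-8-[(triethylsilyl)oxy]germacra-7(11),9-dien-12,6-olide | CC[Si](CC)(CC)O[C@H]1/C=C(/C)[C@H](O[Si](C)(C)C(C)(C)C)CC[C@@]2(C)O[C@@H]2[C@H]2OC(=O)C(CO[Si](C)(C)C(C)(C)C)=C12 | intermediate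
19 | 8-hydroxy compound from 18 | O[C@H]1/C=C(/C)[C@H](O[Si](C)(C)C(C)(C)C)CC[C@@]2(C)O[C@@H]2[C@H]2OC(=O)C(CO[Si](C)(C)C(C)(C)C)=C12 | intermediate
20 | tigloyl chloride, (2E)-2-methylbut-2-enoyl chloride | C/C=C(\C)C(=O)Cl | starting material
21 | 8-O-tiglate of 19 | C/C=C(\C)C(=O)O[C@H]1/C=C(/C)[C@H](O[Si](C)(C)C(C)(C)C)CC[C@@]2(C)O[C@@H]2[C@H]2OC(=O)C(CO[Si](C)(C)C(C)(C)C)=C12 | intermediate
22 | (1R,4R,5R,6S,8S,9Z)-4,5-epoxy-1,13-dihydroxy-8-(tigloyloxy)germacra-7(11),9-dien-12,6-olide | C/C=C(\C)C(=O)O[C@H]1/C=C(/C)[C@H](O)CC[C@@]2(C)O[C@@H]2[C@H]2OC(=O)C(CO)=C12 | target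

Total step count: 14. Longest linear sequence: 13 (steps 2–14, from but-2-yn-1-ol).

**Steps most likely to fail**

**1. Step 11 (labelled step).**
- What may go wrong: the ten-membered oxidative cyclization may be outrun by oligomerization or by coupling at C11. The facial selectivity at C6 may be poor. CO may displace the substrate from nickel (cycloreversion) before it inserts.
- Fallback (known chemistry, sets out from 7, returns at 18): the bonds are made one at a time and the ring is closed elsewhere.
- The zinc–ProPhenol alkynylation of 7 with methyl propiolate should give methyl (4S,5Z)-4-hydroxy-6-iodohept-5-en-2-ynoate F1, which is silylated (Et3SiCl, imidazole) to methyl (4S,5Z)-6-iodo-4-[(triethylsilyl)oxy]hept-5-en-2-ynoate F2.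
- An iodide-triggered halo-aldol (β-iodo Morita–Baylis–Hillman) reaction with monomeric formaldehyde (Et2AlI, CH2Cl2, −78 °C) installs C13 and the C7 iodide. After separation of the geometric isomers it gives methyl (2Z,4S,5Z)-2-(hydroxymethyl)-3,6-diiodo-4-[(triethylsilyl)oxy]hepta-2,5-dienoate F3, protected (t-BuMe2SiCl, imidazole) as its tert-butyldimethylsilyl ether F4.
- Commercial geraniol is epoxidised (Sharpless conditions, D-(−)-diethyl tartrate) to (2R,3R)-2,3-epoxygeraniol F5 and oxidised (TEMPO, PhI(OAc)2) to (2S,3R)-2,3-epoxygeranial F6.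
- An intermolecular Nozaki–Hiyama–Kishi reaction (CrCl2, cat. NiCl2) engages the more electron-poor β-iodoacrylate C–I bond of F4 with F6, and the C6 alkoxide lactonises onto the cis ester to the acyclic iodo butenolide F7.
- Selective ozonolysis of the isopropylidene alkene gives the butenolide C1 aldehyde F8.
- An intramolecular Nozaki–Hiyama–Kishi reaction of the C10 iodide with the C1 aldehyde (same chiral sulfonamide ligand, high dilution) closes the ten-membered ring at C1–C10 to the macrocyclic C1 alcohol F9, whose silylation (t-BuMe2SiCl, imidazole, DMF) gives 18.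

**2. Step 6.**
- What may go wrong: facial selectivity at C1 may be poor, the Z geometry may erode at the alkenylmetal stage, or low-valent nickel may react with the allylic acetate.
- Fallback (sets out from 3 and 11, returns at 12): stereocontrol is moved from C–C bond formation to a reduction. The ligand-free coupling (CrCl2, cat. NiCl2, DMSO) gives the C1-epimeric alcohol mixture F10. Buffered Dess–Martin oxidation gives the Z-enone F11. Corey–Bakshi–Shibata reduction with (S)-1-methyl-3,3-diphenyltetrahydro-1H,3H-pyrrolo[1,2-c][1,3,2]oxazaborole and catecholborane at −78 °C, with the α-methyl alkenyl group as the large substituent, should give the 1R alcohol 12.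

**3. Step 4.**
- What may go wrong: the β-iodoenal may isomerise from Z to E on the Lewis acidic zinc species, or the enantioselectivity may be low with this small hindered enal.
- Fallback (sets out from 7 and 8, returns at 10): the lithium acetylide of 8 (n-BuLi, THF, −78 °C) is added to 7 to give the racemic propargylic alcohol F12. It is oxidised (MnO2) to the alkenyl alkynyl ketone F13 and reduced by the Midland method with B-isopinocampheyl-9-borabicyclo[3.3.1]nonane made from (−)-α-pinene. The alkyne acts as the small group, so the S alcohol 10 should result.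

**Further compounds**

F1 | step 11 | methyl (4S,5Z)-4-hydroxy-6-iodohept-5-en-2-ynoate | O[C@H](C#CC(=O)OC)/C=C(/C)I
F2 | step 11 | methyl (4S,5Z)-6-iodo-4-[(triethylsilyl)oxy]hept-5-en-2-ynoate | CC[Si](CC)(CC)O[C@H](C#CC(=O)OC)/C=C(/C)I
F3 | step 11 | methyl (2Z,4S,5Z)-2-(hydroxymethyl)-3,6-diiodo-4-[(triethylsilyl)oxy]hepta-2,5-dienoate | CC[Si](CC)(CC)O[C@H](/C(I)=C(\CO)C(=O)OC)/C=C(/C)I
F4 | step 11 | tert-butyldimethylsilyl ether of F3 | CC[Si](CC)(CC)O[C@H](/C(I)=C(\CO[Si](C)(C)C(C)(C)C)C(=O)OC)/C=C(/C)I
F5 | step 11 | (2R,3R)-2,3-epoxygeraniol | CC(C)=CCC[C@@]1(C)O[C@@H]1CO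
F6 | step 11 | (2S,3R)-2,3-epoxygeranial | CC(C)=CCC[C@@]1(C)O[C@@H]1C=O
F7 | step 11 | acyclic iodo butenolide (C6–C7 and lactone formed, C1 masked as isopropylidene alkene) | CC[Si](CC)(CC)O[C@H](C1=C(CO[Si](C)(C)C(C)(C)C)C(=O)O[C@@H]1[C@H]1O[C@]1(C)CCC=C(C)C)/C=C(/C)I
F8 | step 11 | butenolide C1 aldehyde | CC[Si](CC)(CC)O[C@H](C1=C(CO[Si](C)(C)C(C)(C)C)C(=O)O[C@@H]1[C@H]1O[C@]1(C)CCC=O)/C=C(/C)I
F9 | step 11 | macrocyclic C1 alcohol (18 without the C1 silyl group) | CC[Si](CC)(CC)O[C@H]1/C=C(/C)[C@H](O)CC[C@@]2(C)O[C@@H]2[C@H]2OC(=O)C(CO[Si](C)(C)C(C)(C)C)=C12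
F10 | step 6 | C1-epimeric alcohol mixture corresponding to 12 | CC[Si](CC)(CC)O[C@H](C#CCO[Si](C)(C)C(C)(C)C)/C=C(/C)C(O)CC/C(C)=C/COC(C)=O
F11 | step 6 | Z-enone (C1 ketone) | CC[Si](CC)(CC)O[C@H](C#CCO[Si](C)(C)C(C)(C)C)/C=C(/C)C(=O)CC/C(C)=C/COC(C)=O
F12 | step 4 | racemic propargylic alcohol corresponding to 10 | OC(C#CCO[Si](C)(C)C(C)(C)C)/C=C(/C)I
F13 | step 4 | (5Z)-1-[(tert-butyldimethylsilyl)oxy]-6-iodohept-5-en-2-yn-4-one | O=C(C#CCO[Si](C)(C)C(C)(C)C)/C=C(/C)I
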